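The carbocycle (ring B: C4a, C5, C6, C7, C8, C8a) is cut at C6–C7 and C8–C8a. Its C7–C8 edge carries no substituent and its all-cis C4a/C5/C8a triad is the signature of a hydrogenated benzene ring, so C7–C8 is delivered as an acetylene equivalent. The precursor is a piperidine-based 1-amido diene (N1–C8a=C4a–C5=C6), made from an L-alanine-derived enyne by ring-closing enyne metathesis. Diels–Alder reaction with phenyl vinyl sulfoxide, sulfenic acid loss and DDQ oxidation give the benzo ring in one operation; one arene hydrogenation, steered by the bought C2 centre and C3, then sets C4a, C5 and C8a.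

Key step: step 10

Remark: (R)-2-propyloxirane, (5-chloropent-1-yn-1-yl)trimethylsilane, Boc-L-alanine N-methoxy-N-methylamide, phenyl vinyl sulfoxide, (E)-hex-2-enal and malonic acid are taken as commercial; the dienoic acid is made (step 13) in case it cannot be bought, and lepadin H is delivered as the free base.

Step 1
Reactants: 1 (R)-2-propyloxirane; 2 (5-chloropent-1-yn-1-yl)trimethylsilane
Product: 4 (4R)-10-(trimethylsilyl)dec-9-yn-4-ol, via Grignard reagent 3 (not isolated)
Conditions: Mg, THF, reflux; then CuI (10 mol %), 1, THF, −30 to 0 °C; aq. NH4Cl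
Reagents that add atoms: none
Why: Copper-catalysed opening of a terminal epoxide by a primary Grignard reagent occurs at the CH2 carbon, so the purchased stereocentre (later C5' of the side chain) is carried over unchanged.

Step 2
Reactants: 4 (4R)-10-(trimethylsilyl)dec-9-yn-4-ol
Product: 5 tert-butyldimethyl{[(4R)-10-(trimethylsilyl)dec-9-yn-4-yl]oxy}silane
Conditions: TBSCl, imidazole, DMF, rt
Reagents that add atoms: tert-butyldimethylsilyl chloride, CC(C)(C)[Si](C)(C)Cl
Why: Standard silylation of a secondary alcohol gives a TBS ether that should survive organolithium, Lewis acid, metathesis and hydrogenation conditions and fall only in the final acid step.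

Step 3
Reactants: 6 Boc-L-alanine N-methoxy-N-methylamide
Product: 7 tert-butyl N-[(2S)-4-chloro-3-oxobutan-2-yl]carbamate
Conditions: ICH2Cl, MeLi·LiBr, THF/Et2O, −78 °C; aq. NH4Cl
Reagents that add atoms: chloroiodomethane, ClCI
Why: Chloromethyllithium formed by iodine–lithium exchange adds once to the Weinreb amide through a chelated tetrahedral adduct, a known homologation to α-chloromethyl ketones that should not racemise the α-carbon (C2).

Step 4
Reactants: 7 tert-butyl N-[(2S)-4-chloro-3-oxobutan-2-yl]carbamate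
Product: 8 tert-butyl N-[(2S,3S)-4-chloro-3-hydroxybutan-2-yl]carbamate
Conditions: Al(OiPr)3, i-PrOH, 50 °C
Reagents that add atoms: none
Why: Meerwein–Ponndorf–Verley reduction of a carbamate-protected α-amino chloromethyl ketone should deliver hydride within an aluminium chelate of ketone and carbamate on the face away from the C2 methyl, giving the anti (erythro) chlorohydrin and thereby fixing C3 from C2.

Step 5
Reactants: 8 tert-butyl N-[(2S,3S)-4-chloro-3-hydroxybutan-2-yl]carbamate
Product: 9 tert-butyl N-[(1S)-1-[(2S)-oxiran-2-yl]ethyl]carbamate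
Conditions: KOH, EtOH, 0 °C to rt
Reagents that add atoms: none
Why: Intramolecular Williamson displacement of the primary chloride closes the epoxide without touching either stereocentre.

Step 6
Reactants: 5 tert-butyldimethyl{[(4R)-10-(trimethylsilyl)dec-9-yn-4-yl]oxy}silane; 9 tert-butyl N-[(1S)-1-[(2S)-oxiran-2-yl]ethyl]carbamate
Product: 11 tert-butyl N-[(2S,3R,11R)-11-[(tert-butyldimethylsilyl)oxy]-3-hydroxytetradec-5-yn-2-yl]carbamate, via lithium acetylide 10 (not isolated)
Conditions: 5 (2.2 equiv), MeLi (halide-free), THF, 0 °C to rt; then BF3·OEt2, 9, −78 °C; aq. NH4Cl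
Reagents that add atoms: none
Why: MeLi cleaves the alkynyl–silicon bond to the lithium acetylide, which opens the terminal epoxide at CH2 under BF3 activation (Yamaguchi–Hirao alkynylation) and so joins the two fragments at C4–C4a with C2 and C3 untouched.

Step 7
Reactants: 11 tert-butyl N-[(2S,3R,11R)-11-[(tert-butyldimethylsilyl)oxy]-3-hydroxytetradec-5-yn-2-yl]carbamate
Product: 13 (2S,3R,11R)-11-[(tert-butyldimethylsilyl)oxy]-3-[(triethylsilyl)oxy]tetradec-5-yn-2-amine, via silyl carbamate 12 (not isolated)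
Conditions: TESOTf, 2,6-lutidine, CH2Cl2, 0 °C to rt; then aq. NaHCO3
Reagents that add atoms: triethylsilyl trifluoromethanesulfonate, CC[Si](CC)(CC)OS(=O)(=O)C(F)(F)F
Why: Silyl triflate with 2,6-lutidine (Ohfune conditions) silylates the alcohol and turns the tert-butyl carbamate into a silyl carbamate that loses CO2 on hydrolysis, so the free amine and the temporary C3 O-TES ether arise together while the TBS ether and the alkyne stay intact.

Step 8
Reactants: 13 (2S,3R,11R)-11-[(tert-butyldimethylsilyl)oxy]-3-[(triethylsilyl)oxy]tetradec-5-yn-2-amine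
Product: 15 tert-butyl N-ethenyl-N-[(2S,3R,11R)-11-[(tert-butyldimethylsilyl)oxy]-3-[(triethylsilyl)oxy]tetradec-5-yn-2-yl]carbamate, via N-ethylidene amine 14 (not isolated)
Conditions: MeCHO, MgSO4, CH2Cl2, 0 °C; then Boc2O, DMAP, Et3N, 0 °C to rt
Reagents that add atoms: acetaldehyde, CC=O; di-tert-butyl dicarbonate, CC(C)(C)OC(=O)OC(=O)OC(C)(C)C
Why: N-Acylation of an aldimine followed by loss of its α-proton is the classical entry to N-alkyl-N-vinyl carbamates, and the O-TES group keeps the amino alcohol from closing to an oxazolidine.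

Step 9
Reactants: 15 tert-butyl N-ethenyl-N-[(2S,3R,11R)-11-[(tert-butyldimethylsilyl)oxy]-3-[(triethylsilyl)oxy]tetradec-5-yn-2-yl]carbamate
Product: 16 tert-butyl (2S,3R)-5-[(7R)-7-[(tert-butyldimethylsilyl)oxy]dec-1-en-2-yl]-2-methyl-3-[(triethylsilyl)oxy]-3,4-dihydro-2H-pyridine-1-carboxylate
Conditions: second-generation Grubbs catalyst RuCl2(=CHPh)(PCy3)(H2IMes) (10 mol %), ethylene (1 atm), toluene, 80 °C
Reagents that add atoms: none
Why: Exo-mode ring-closing enyne metathesis joins the enamide CH (C8a) to the proximal alkyne carbon (C4a) in a six-membered ring and leaves the distal alkyne carbon (C5) as a 1-alkylvinyl group, which gives the 1-amido diene directly, N-acyl enamides being competent partners in ruthenium-catalysed ring-closing metathesis.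

Step 10
Reactants: 16 tert-butyl (2S,3R)-5-[(7R)-7-[(tert-butyldimethylsilyl)oxy]dec-1-en-2-yl]-2-methyl-3-[(triethylsilyl)oxy]-3,4-dihydro-2H-pyridine-1-carboxylate; 17 phenyl vinyl sulfoxide
Product: 20 tert-butyl (2S,3R)-5-[(5R)-5-[(tert-butyldimethylsilyl)oxy]octyl]-2-methyl-3-[(triethylsilyl)oxy]-3,4-dihydro-2H-quinoline-1-carboxylate, via sulfoxide cycloadduct 18 (not isolated), via dihydroarene 19 (not isolated)
Conditions: 17 (3 equiv), K2CO3, toluene, 120 °C (sealed tube); then DDQ, rt
Reagents that add atoms: none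
Why: The semicyclic 1-(N-acylamino)diene N1–C8a=C4a–C5=C6 (HOMO raised by the carbamate nitrogen, largest coefficient at the C6 methylene) adds phenyl vinyl sulfoxide in a concerted, asynchronous, normal-demand [4+2] cycloaddition that forms C6–C7 and C8–C8a suprafacially in one event; the closest known reactions are the Diels–Alder reactions of Oppolzer/Overman dienamides and the use of phenyl vinyl sulfoxide as an acetylene equivalent. Ring B is thus closed by intermolecular [4+2] cycloaddition onto the preformed piperidine (ring A). At the reaction temperature the adduct should lose benzenesulfenic acid by syn elimination, and DDQ then removes H6 and H8a from the cyclohexadiene to give the benzene ring. The stereocentres created in the cycloaddition (C8a, C8 and sulfur) are all erased by the aromatisation, so no new stereocentre has to be controlled and neither facial, endo/exo nor regiochemical selectivity is required. What the step does need is reactivity and periselectivity of the diene: the ring holds the nitrogen on the outside of the diene, the 1,1-disubstituted C5=C6 terminus is unhindered and the s-cis conformer is accessible, while K2CO3 buffers the sulfenic acid so that the enecarbamate, the Boc group and the silyl ethers should survive. C2, C3 and C5' lie outside the reacting π system and are not touched.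

Step 11
Reactants: 20 tert-butyl (2S,3R)-5-[(5R)-5-[(tert-butyldimethylsilyl)oxy]octyl]-2-methyl-3-[(triethylsilyl)oxy]-3,4-dihydro-2H-quinoline-1-carboxylate
Product: 21 tert-butyl (2S,3R)-5-[(5R)-5-[(tert-butyldimethylsilyl)oxy]octyl]-3-hydroxy-2-methyl-3,4-dihydro-2H-quinoline-1-carboxylate
Conditions: PPTS, MeOH, 0 °C to rt
Reagents that add atoms: none
Why: Mild acid methanolysis removes the secondary triethylsilyl ether much faster than the TBS ether, freeing only the C3 hydroxyl.

Step 12
Reactants: 21 tert-butyl (2S,3R)-5-[(5R)-5-[(tert-butyldimethylsilyl)oxy]octyl]-3-hydroxy-2-methyl-3,4-dihydro-2H-quinoline-1-carboxylate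
Product: 22 tert-butyl (2S,3R,4aS,5S,8aR)-5-[(5R)-5-[(tert-butyldimethylsilyl)oxy]octyl]-3-hydroxy-2-methyl-octahydro-2H-quinoline-1-carboxylate
Conditions: H2 (60–80 bar), Rh/Al2O3 (5 wt %), i-PrOH/hexane, 50 °C
Reagents that add atoms: none
Why: Heterogeneous rhodium should add three H2 to one face of the arene (all-cis H4a, H5, H8a), and that face is chosen by the substrate, because A(1,3) strain with the N-Boc group holds the C2 methyl pseudoaxial on one face while the trans C3 hydroxyl on the other face can anchor the substrate on the metal (haptophilic effect), so hydrogen should enter syn to OH and anti to CH3 and give the 2,8a-cis, all-cis C4a/C5/C8a arrangement.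

Step 13
Reactants: 23 (E)-hex-2-enal; 24 malonic acid
Product: 26 (2E,4E)-octa-2,4-dienoic acid, via alkylidenemalonic acid 25 (not isolated)
Conditions: pyridine, piperidine (cat.), 90 °C
Reagents that add atoms: none
Why: Knoevenagel–Doebner condensation with decarboxylation should form the new double bond with (E) geometry and keep the existing (E)-alkene.

Step 14
Reactants: 22 tert-butyl (2S,3R,4aS,5S,8aR)-5-[(5R)-5-[(tert-butyldimethylsilyl)oxy]octyl]-3-hydroxy-2-methyl-octahydro-2H-quinoline-1-carboxylate; 26 (2E,4E)-octa-2,4-dienoic acid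
Product: 28 tert-butyl (2S,3R,4aS,5S,8aR)-5-[(5R)-5-[(tert-butyldimethylsilyl)oxy]octyl]-2-methyl-3-{[(2E,4E)-octa-2,4-dienoyl]oxy}-octahydro-2H-quinoline-1-carboxylate, via mixed anhydride 27 (not isolated)
Conditions: 26, 2,4,6-trichlorobenzoyl chloride, Et3N, THF, rt; then 22, DMAP, toluene, rt
Reagents that add atoms: none
Why: Yamaguchi esterification acylates the hindered secondary C3 hydroxyl, the only free OH while nitrogen is blocked as its carbamate, with retention at C3.

Step 15
Reactants: 28 tert-butyl (2S,3R,4aS,5S,8aR)-5-[(5R)-5-[(tert-butyldimethylsilyl)oxy]octyl]-2-methyl-3-{[(2E,4E)-octa-2,4-dienoyl]oxy}-octahydro-2H-quinoline-1-carboxylate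
Product: 29 lepadin H
Conditions: TFA/CH2Cl2/H2O, 0 °C to rt; aq. NaHCO3
Reagents that add atoms: none
Why: Acidolysis removes the Boc group and the TBS ether in one operation, the dienoate ester is stable to acid, and O-to-N acyl shift is not expected because N1 and the C3 oxygen can only meet through a bridged transition state.

Compound list

1 | (R)-2-propyloxirane | CCC[C@@H]1CO1 | starting material
2 | (5-chloropent-1-yn-1-yl)trimethylsilane | C[Si](C)(C)C#CCCCCl | starting material
3 | [5-(trimethylsilyl)pent-4-yn-1-yl]magnesium chloride | C[Si](C)(C)C#CCCC[Mg]Cl | intermediate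
4 | (4R)-10-(trimethylsilyl)dec-9-yn-4-ol | CCC[C@@H](O)CCCCC#C[Si](C)(C)C | intermediate
5 | tert-butyldimethyl{[(4R)-10-(trimethylsilyl)dec-9-yn-4-yl]oxy}silane | CCC[C@@H](O[Si](C)(C)C(C)(C)C)CCCCC#C[Si](C)(C)C | intermediate
6 | tert-butyl N-[(2S)-1-[methoxy(methyl)amino]-1-oxopropan-2-yl]carbamate (Boc-L-alanine N-methoxy-N-methylamide) | C[C@H](NC(=O)OC(C)(C)C)C(=O)N(C)OC | starting material
7 | tert-butyl N-[(2S)-4-chloro-3-oxobutan-2-yl]carbamate | C[C@H](NC(=O)OC(C)(C)C)C(=O)CCl | intermediate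
8 | tert-butyl N-[(2S,3S)-4-chloro-3-hydroxybutan-2-yl]carbamate | C[C@H](NC(=O)OC(C)(C)C)[C@H](O)CCl | intermediate
9 | tert-butyl N-[(1S)-1-[(2S)-oxiran-2-yl]ethyl]carbamate | C[C@H](NC(=O)OC(C)(C)C)[C@H]1CO1 | intermediate
10 | {(7R)-7-[(tert-butyldimethylsilyl)oxy]dec-1-yn-1-yl}lithium | [Li]C#CCCCC[C@@H](CCC)O[Si](C)(C)C(C)(C)C | intermediate
11 | tert-butyl N-[(2S,3R,11R)-11-[(tert-butyldimethylsilyl)oxy]-3-hydroxytetradec-5-yn-2-yl]carbamate | C[C@H](NC(=O)OC(C)(C)C)[C@H](O)CC#CCCCC[C@@H](CCC)O[Si](C)(C)C(C)(C)C | intermediate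
12 | triethylsilyl N-[(2S,3R,11R)-11-[(tert-butyldimethylsilyl)oxy]-3-[(triethylsilyl)oxy]tetradec-5-yn-2-yl]carbamate | C[C@H](NC(=O)O[Si](CC)(CC)CC)[C@H](O[Si](CC)(CC)CC)CC#CCCCC[C@@H](CCC)O[Si](C)(C)C(C)(C)C | intermediate
13 | (2S,3R,11R)-11-[(tert-butyldimethylsilyl)oxy]-3-[(triethylsilyl)oxy]tetradec-5-yn-2-amine | C[C@H](N)[C@H](O[Si](CC)(CC)CC)CC#CCCCC[C@@H](CCC)O[Si](C)(C)C(C)(C)C | intermediate
14 | (E)-N-[(2S,3R,11R)-11-[(tert-butyldimethylsilyl)oxy]-3-[(triethylsilyl)oxy]tetradec-5-yn-2-yl]ethanimine | C/C=N/[C@@H](C)[C@H](O[Si](CC)(CC)CC)CC#CCCCC[C@@H](CCC)O[Si](C)(C)C(C)(C)C | intermediate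
15 | tert-butyl N-ethenyl-N-[(2S,3R,11R)-11-[(tert-butyldimethylsilyl)oxy]-3-[(triethylsilyl)oxy]tetradec-5-yn-2-yl]carbamate | C[C@H](N(C=C)C(=O)OC(C)(C)C)[C@H](O[Si](CC)(CC)CC)CC#CCCCC[C@@H](CCC)O[Si](C)(C)C(C)(C)C | intermediate
16 | tert-butyl (2S,3R)-5-[(7R)-7-[(tert-butyldimethylsilyl)oxy]dec-1-en-2-yl]-2-methyl-3-[(triethylsilyl)oxy]-3,4-dihydro-2H-pyridine-1-carboxylate | C[C@H]1[C@H](O[Si](CC)(CC)CC)CC(C(=C)CCCC[C@@H](CCC)O[Si](C)(C)C(C)(C)C)=CN1C(=O)OC(C)(C)C | intermediate
17 | phenyl vinyl sulfoxide | C=CS(=O)c1ccccc1 | starting material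
18 | tert-butyl (2S,3R)-5-[(5R)-5-[(tert-butyldimethylsilyl)oxy]octyl]-2-methyl-8-(phenylsulfinyl)-3-[(triethylsilyl)oxy]-3,4,6,7,8,8a-hexahydro-2H-quinoline-1-carboxylate (mixture at C8, C8a and sulfur) | C[C@H]1[C@H](O[Si](CC)(CC)CC)CC2=C(CCCC[C@@H](CCC)O[Si](C)(C)C(C)(C)C)CCC(S(=O)c3ccccc3)C2N1C(=O)OC(C)(C)C | intermediate
19 | tert-butyl (2S,3R)-5-[(5R)-5-[(tert-butyldimethylsilyl)oxy]octyl]-2-methyl-3-[(triethylsilyl)oxy]-3,4,6,8a-tetrahydro-2H-quinoline-1-carboxylate (mixture at C8a) | C[C@H]1[C@H](O[Si](CC)(CC)CC)CC2=C(CCCC[C@@H](CCC)O[Si](C)(C)C(C)(C)C)CC=CC2N1C(=O)OC(C)(C)C | intermediate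
20 | tert-butyl (2S,3R)-5-[(5R)-5-[(tert-butyldimethylsilyl)oxy]octyl]-2-methyl-3-[(triethylsilyl)oxy]-3,4-dihydro-2H-quinoline-1-carboxylate | C[C@H]1[C@H](O[Si](CC)(CC)CC)Cc2c(CCCC[C@@H](CCC)O[Si](C)(C)C(C)(C)C)cccc2N1C(=O)OC(C)(C)C | intermediate
21 | tert-butyl (2S,3R)-5-[(5R)-5-[(tert-butyldimethylsilyl)oxy]octyl]-3-hydroxy-2-methyl-3,4-dihydro-2H-quinoline-1-carboxylate | C[C@H]1[C@H](O)Cc2c(CCCC[C@@H](CCC)O[Si](C)(C)C(C)(C)C)cccc2N1C(=O)OC(C)(C)C | intermediate
22 | tert-butyl (2S,3R,4aS,5S,8aR)-5-[(5R)-5-[(tert-butyldimethylsilyl)oxy]octyl]-3-hydroxy-2-methyl-octahydro-2H-quinoline-1-carboxylate | O[C@@H]1C[C@H]2[C@@H](CCCC[C@@H](CCC)O[Si](C)(C)C(C)(C)C)CCC[C@H]2N(C(=O)OC(C)(C)C)[C@H]1C | intermediate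
23 | (E)-hex-2-enal | CCC/C=C/C=O | starting material
24 | malonic acid | OC(=O)CC(=O)O | starting material
25 | 2-[(2E)-hex-2-en-1-ylidene]propanedioic acid | CCC/C=C/C=C(C(=O)O)C(=O)O | intermediate
26 | (2E,4E)-octa-2,4-dienoic acid | CCC/C=C/C=C/C(=O)O | intermediate
27 | (2E,4E)-octa-2,4-dienoic 2,4,6-trichlorobenzoic anhydride | CCC/C=C/C=C/C(=O)OC(=O)c1c(Cl)cc(Cl)cc1Cl | intermediate
28 | tert-butyl (2S,3R,4aS,5S,8aR)-5-[(5R)-5-[(tert-butyldimethylsilyl)oxy]octyl]-2-methyl-3-{[(2E,4E)-octa-2,4-dienoyl]oxy}-octahydro-2H-quinoline-1-carboxylate | CCC/C=C/C=C/C(=O)O[C@@H]1C[C@H]2[C@@H](CCCC[C@@H](CCC)O[Si](C)(C)C(C)(C)C)CCC[C@H]2N(C(=O)OC(C)(C)C)[C@H]1C | intermediate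
29 | lepadin H, (2S,3R,4aS,5S,8aR)-5-[(5R)-5-hydroxyoctyl]-2-methyl-decahydroquinolin-3-yl (2E,4E)-octa-2,4-dienoate | CCC/C=C/C=C/C(=O)O[C@@H]1C[C@H]2[C@@H](CCCC[C@H](O)CCC)CCC[C@H]2N[C@H]1C | target

Total step count: 15. Longest linear sequence: 12 steps (steps 3 to 12, then 14 and 15).

Steps most likely to fail

1. Step 10. The cycloaddition may be too slow at a temperature the diene tolerates, so that [1,5]-hydrogen shift in the diene or addition of sulfenic acid to the enecarbamate competes. Fallback: starting from 16, the cycloaddition is run with the far more reactive (E)-1,2-bis(phenylsulfonyl)ethylene (toluene, 80 °C), which forms the same two bonds and should give tert-butyl (2S,3R)-5-[(5R)-5-[(tert-butyldimethylsilyl)oxy]octyl]-2-methyl-7,8-bis(phenylsulfonyl)-3-[(triethylsilyl)oxy]-3,4,6,7,8,8a-hexahydro-2H-quinoline-1-carboxylate F1; twofold base-induced elimination of benzenesulfinic acid (DBU, toluene, 80 °C) then aromatises ring B and the route is rejoined at 20.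

2. Step 12. Facial selectivity of the arene hydrogenation may be poor, because the pseudoaxial C3 hydroxyl sits on the very face to which hydrogen has to add and may shield it instead of anchoring the catalyst. Fallback: starting from 21, C3 is oxidised with Dess–Martin periodinane to tert-butyl (2S)-5-[(5R)-5-[(tert-butyldimethylsilyl)oxy]octyl]-2-methyl-3-oxo-3,4-dihydro-2H-quinoline-1-carboxylate F2. NaBH4 should then attack anti to the pseudoaxial C2 methyl and give the cis alcohol tert-butyl (2S,3S)-5-[(5R)-5-[(tert-butyldimethylsilyl)oxy]octyl]-3-hydroxy-2-methyl-3,4-dihydro-2H-quinoline-1-carboxylate F3, whose hydroxyl is pseudoequatorial. Hydrogenation (H2, Rh/Al2O3) is now differentiated by the C2 methyl alone and should give tert-butyl (2S,3S,4aS,5S,8aR)-5-[(5R)-5-[(tert-butyldimethylsilyl)oxy]octyl]-3-hydroxy-2-methyl-octahydro-2H-quinoline-1-carboxylate F4. Mitsunobu esterification with 26 (PPh3, DIAD, THF) installs the dienoate with inversion at C3 and rejoins the route at 28.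

3. Step 9. The catalyst may stall as a stabilised ruthenium aminocarbene on the enamide, or closure may go partly in the endo mode to a seven-membered ring. Fallback: starting from 15, the alkyne is first consumed by cross enyne metathesis with ethylene alone (second-generation Grubbs catalyst RuCl2(=CHPh)(PCy3)(H2IMes), ethylene, CH2Cl2, rt), which should give the acyclic triene tert-butyl N-ethenyl-N-[(2S,3R,11R)-11-[(tert-butyldimethylsilyl)oxy]-5,6-dimethylidene-3-[(triethylsilyl)oxy]tetradecan-2-yl]carbamate F5. Ring A is then closed in a separate enamide–olefin ring-closing metathesis (second-generation Hoveyda–Grubbs catalyst RuCl2(=CH-C6H4-2-OiPr)(H2IMes), toluene, 80 °C, ethylene swept out), and the route is rejoined at 16.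

Further compounds

F1 | step 10 | tert-butyl (2S,3R)-5-[(5R)-5-[(tert-butyldimethylsilyl)oxy]octyl]-2-methyl-7,8-bis(phenylsulfonyl)-3-[(triethylsilyl)oxy]-3,4,6,7,8,8a-hexahydro-2H-quinoline-1-carboxylate | C[C@H]1[C@H](O[Si](CC)(CC)CC)CC2=C(CCCC[C@@H](CCC)O[Si](C)(C)C(C)(C)C)CC(S(=O)(=O)c3ccccc3)C(S(=O)(=O)c3ccccc3)C2N1C(=O)OC(C)(C)C
F2 | step 12 | tert-butyl (2S)-5-[(5R)-5-[(tert-butyldimethylsilyl)oxy]octyl]-2-methyl-3-oxo-3,4-dihydro-2H-quinoline-1-carboxylate | C[C@H]1C(=O)Cc2c(CCCC[C@@H](CCC)O[Si](C)(C)C(C)(C)C)cccc2N1C(=O)OC(C)(C)C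
F3 | step 12 | tert-butyl (2S,3S)-5-[(5R)-5-[(tert-butyldimethylsilyl)oxy]octyl]-3-hydroxy-2-methyl-3,4-dihydro-2H-quinoline-1-carboxylate | C[C@H]1[C@@H](O)Cc2c(CCCC[C@@H](CCC)O[Si](C)(C)C(C)(C)C)cccc2N1C(=O)OC(C)(C)C
F4 | step 12 | tert-butyl (2S,3S,4aS,5S,8aR)-5-[(5R)-5-[(tert-butyldimethylsilyl)oxy]octyl]-3-hydroxy-2-methyl-octahydro-2H-quinoline-1-carboxylate | O[C@H]1C[C@H]2[C@@H](CCCC[C@@H](CCC)O[Si](C)(C)C(C)(C)C)CCC[C@H]2N(C(=O)OC(C)(C)C)[C@H]1C
F5 | step 9 | tert-butyl N-ethenyl-N-[(2S,3R,11R)-11-[(tert-butyldimethylsilyl)oxy]-5,6-dimethylidene-3-[(triethylsilyl)oxy]tetradecan-2-yl]carbamate | C[C@H](N(C=C)C(=O)OC(C)(C)C)[C@H](O[Si](CC)(CC)CC)CC(=C)C(=C)CCCC[C@@H](CCC)O[Si](C)(C)C(C)(C)C
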